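**Assumption:** the target SMILES has no stereocentre and no E/Z-defined double bond (the prenyl alkene carries two identical methyls), so Kuwanon A is achiral and "single enantiomer" needs no stereocontrol.

## Retrosynthetic overview

1. Kuwanon A ⇐ its tris-MOM ether; global acid deprotection is the last step.
2. The flavone pyranone ring is formed last, in one step: Rh-catalysed oxidative aldehyde C–H / phenol O–H [4+2] annulation of an A-ring salicylaldehyde with an aryl–prenyl internal alkyne. This makes C4–C3 and C2–O1 and delivers the 2-aryl and 3-prenyl groups together, with no Baker–Venkataraman or chalcone sequence and no late C3-prenylation.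
3. The skipped enyne ⇐ terminal aryl alkyne + prenyl bromide (Cu); the alkyne ⇐ chromene-8-carbaldehyde (Ohira–Bestmann).
4. The B-ring 2H-pyran is formed first, by an aryl 1,1-dimethylpropargyl ether Claisen/6π cascade on 2,4-dihydroxybenzaldehyde; the ortho-CHO blocks one ortho site, so the angular regiochemistry is forced.
5. Ring order: both benzene rings are purchased; B-ring pyran first; flavone C-ring last.

## Route

**Step 1**
Reactants: 1 (2,4-dihydroxybenzaldehyde); 2 (chloromethyl methyl ether, MOMCl)
Product: 3 (2-hydroxy-4-(methoxymethoxy)benzaldehyde)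
Conditions: MOMCl (1.1 equiv), K2CO3, acetone, 0 °C → rt
Reagents that add atoms: 2, MOMCl, COCCl
Why: Selective Williamson-type O-alkylation, because the 2-OH is hydrogen-bonded to the aldehyde and much less nucleophilic than the 4-OH; no stereocentre formed.

**Step 2**
Reactants: 3; 4 (3-chloro-3-methylbut-1-yne)
Product: 5 (4-(methoxymethoxy)-2-[(2-methylbut-3-yn-2-yl)oxy]benzaldehyde)
Conditions: 4 (2 equiv), DBU, CuCl2·2H2O (1 mol %), MeCN, 0 °C → rt
Reagents that add atoms: 4, 3-chloro-3-methylbut-1-yne, C#CC(C)(C)Cl
Why: Cu-catalysed propargylic etherification (via a copper–allenylidene/propargyl cation equivalent), which works on hindered and electron-poor phenols and leaves the aldehyde and MOM ether untouched; no stereocentre formed.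

**Step 3**
Reactants: 5
Product: 6 (5-(methoxymethoxy)-2,2-dimethyl-2H-chromene-8-carbaldehyde)
Conditions: o-xylene, 140 °C, sealed tube
Reagents that add atoms: none
Why: Aryl propargyl ether Claisen rearrangement, then enolisation, 1,5-H shift and oxa-6π electrocyclisation; the only free ortho position is C3 (the other carries CHO), so the pyran oxygen ends up next to the formyl-bearing carbon as the target requires; no stereocentre formed.

**Step 4**
Reactants: 6; 7 (dimethyl (1-diazo-2-oxopropyl)phosphonate, Ohira–Bestmann reagent)
Product: 8 (8-ethynyl-5-(methoxymethoxy)-2,2-dimethyl-2H-chromene)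
Conditions: 7 (1.5 equiv), K2CO3, MeOH, 0 °C → rt
Reagents that add atoms: 7, Ohira–Bestmann reagent, COP(=O)(OC)C(=[N+]=[N-])C(C)=O (contributes one carbon)
Why: Seyferth–Gilbert homologation (Ohira–Bestmann modification) converts ArCHO to ArC≡CH under mild base that the MOM ether and chromene tolerate; no stereocentre formed.

**Step 5**
Reactants: 8; 9 (prenyl bromide, 1-bromo-3-methylbut-2-ene)
Product: 10 (5-(methoxymethoxy)-2,2-dimethyl-8-(5-methylhex-4-en-1-yn-1-yl)-2H-chromene)
Conditions: 9 (1.3 equiv), CuI (10 mol %), K2CO3, NaI, DMF, rt, degassed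
Reagents that add atoms: 9, prenyl bromide, CC(C)=CCBr
Why: Cu(I)-catalysed allylation of a terminal alkyne (copper acetylide plus allylic halide), which attacks the unhindered primary terminus of prenyl bromide to give the linear skipped enyne, while the mild carbonate base avoids isomerisation to the conjugated enyne or allene; no stereocentre formed.

**Step 6**
Reactants: 11 (2,4,6-trihydroxybenzaldehyde); 2 (MOMCl)
Product: 12 (2-hydroxy-4,6-bis(methoxymethoxy)benzaldehyde)
Conditions: MOMCl (2.1 equiv), i-Pr2NEt, CH2Cl2, 0 °C → rt
Reagents that add atoms: 2, MOMCl, COCCl (two equivalents incorporated)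
Why: Chelation-controlled selective O-alkylation; after the first ortho-OH is capped, the remaining ortho-OH is locked in a hydrogen bond to the aldehyde and stays free, as the annulation needs; no stereocentre formed.

**Step 7 (key step)**
Reactants: 10; 12 (1.3 equiv)
Product: 13 (5,7-bis(methoxymethoxy)-2-[5-(methoxymethoxy)-2,2-dimethyl-2H-chromen-8-yl]-3-(3-methylbut-2-en-1-yl)-4H-chromen-4-one)
Conditions: [RhCl(cod)]2 (2.5 mol %), 1,2,3,4-tetraphenylcyclopentadiene (10 mol %), Cu(OAc)2·H2O (2.1 equiv), o-xylene, 130 °C, N2
Reagents that add atoms: none (Cu(OAc)2 is only the terminal oxidant; the two reactants lose 2 H)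
Why: Rh-catalysed oxidative aldehyde C–H / phenol O–H [4+2] annulation with an internal alkyne: phenoxide-directed formyl C–H rhodation gives an acyl-rhodacycle, the alkyne inserts with its aryl-bearing carbon on Rh (the usual regiochemistry for aryl alkyl alkynes in this reaction class), and C–O reductive elimination closes the chromone with aryl at C2 and prenyl at C3; the reaction type is known, but the skipped-enyne / 6-alkoxysalicylaldehyde pairing is an untested substrate extension; no stereocentre formed.

**Step 8**
Reactants: 13
Product: 14 (Kuwanon A, 5,7-dihydroxy-2-(5-hydroxy-2,2-dimethyl-2H-chromen-8-yl)-3-(3-methylbut-2-en-1-yl)-4H-chromen-4-one)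
Conditions: 3 M aq HCl, MeOH, 55 °C
Reagents that add atoms: none
Why: Acid-catalysed acetal (MOM) methanolysis frees all three phenols; the prenyl group cannot cyclise because the adjacent 2'-oxygen is already tied up in the chromene and no free ortho-OH flanks it; no stereocentre formed.

## Compound list

1 | 2,4-dihydroxybenzaldehyde | O=Cc1ccc(O)cc1O | starting material
2 | chloromethyl methyl ether (MOMCl) | COCCl | starting material (reagent)
3 | 2-hydroxy-4-(methoxymethoxy)benzaldehyde | O=Cc1ccc(OCOC)cc1O | intermediate
4 | 3-chloro-3-methylbut-1-yne | C#CC(C)(C)Cl | starting material (reagent)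
5 | 4-(methoxymethoxy)-2-[(2-methylbut-3-yn-2-yl)oxy]benzaldehyde | O=Cc1ccc(OCOC)cc1OC(C)(C)C#C | intermediate
6 | 5-(methoxymethoxy)-2,2-dimethyl-2H-chromene-8-carbaldehyde | O=Cc1ccc(OCOC)c2C=CC(C)(C)Oc12 | intermediate
7 | dimethyl (1-diazo-2-oxopropyl)phosphonate | COP(=O)(OC)C(=[N+]=[N-])C(C)=O | starting material (reagent)
8 | 8-ethynyl-5-(methoxymethoxy)-2,2-dimethyl-2H-chromene | C#Cc1ccc(OCOC)c2C=CC(C)(C)Oc12 | intermediate
9 | prenyl bromide (1-bromo-3-methylbut-2-ene) | CC(C)=CCBr | starting material (reagent)
10 | 5-(methoxymethoxy)-2,2-dimethyl-8-(5-methylhex-4-en-1-yn-1-yl)-2H-chromene | CC(C)=CCC#Cc1ccc(OCOC)c2C=CC(C)(C)Oc12 | intermediate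
11 | 2,4,6-trihydroxybenzaldehyde | O=Cc1c(O)cc(O)cc1O | starting material
12 | 2-hydroxy-4,6-bis(methoxymethoxy)benzaldehyde | O=Cc1c(O)cc(OCOC)cc1OCOC | intermediate
13 | 5,7-bis(methoxymethoxy)-2-[5-(methoxymethoxy)-2,2-dimethyl-2H-chromen-8-yl]-3-(3-methylbut-2-en-1-yl)-4H-chromen-4-one | CC(C)=CCc1c(-c2ccc(OCOC)c3c2OC(C)(C)C=C3)oc2cc(OCOC)cc(OCOC)c2c1=O | intermediate
14 | Kuwanon A | CC(C)=CCc1c(-c2ccc(O)c3c2OC(C)(C)C=C3)oc2cc(O)cc(O)c2c1=O | target

## Summary

**Total steps:** 8
**Longest linear sequence:** 7 (steps 1 → 2 → 3 → 4 → 5 → 7 → 8); step 6 is a one-step side branch.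

**Three steps most likely to fail, with fallbacks**

1. **Step 7 (Rh oxidative annulation).** Risks: isomerisation or side reactions of the skipped enyne at 130 °C, decarbonylation of the acyl-Rh intermediate, a sluggish hindered alkyne, and partial MOM loss (harmless, since step 8 removes them anyway).
   Fallback: abandon the C–H annulation and use the conventional route. Pinnick-oxidise aldehyde 6 to the acid, esterify with 2-hydroxy-4,6-bis(methoxymethoxy)acetophenone, run a Baker–Venkataraman rearrangement, C-prenylate the 1,3-diketone with prenyl bromide/K2CO3, and cyclodehydrate to 13.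

2. **Step 5 (Cu-catalysed alkyne prenylation).** Risks: SN2' (reverse-prenyl) product, Glaser homocoupling, and enyne-to-allene isomerisation.
   Fallback: carry the prenyl group in masked form. Open ethylene oxide with the lithium acetylide of 8 (BF3·OEt2) and silylate to Ar–C≡C–CH2CH2OTBS. After the step-7 annulation, desilylate, oxidise to the aldehyde (Dess–Martin) and install the alkene by Wittig reaction with isopropylidene-triphenylphosphorane. This also removes the skipped enyne from the Rh step.

3. **Step 2 (propargylation of the chelated, hindered 2-OH, feeding the Claisen in step 3).** Risks: low conversion or base-induced decomposition of the tertiary propargyl chloride.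
   Fallback: build the chromene by ortho-metalation and oxidative cyclisation instead. Lithiate 1,3-bis(methoxymethoxy)benzene at C2 and prenylate (CuI, prenyl bromide); lithiate again ortho to OMOM and formylate with DMF; selectively remove the MOM ortho to the CHO (chelation-assisted); then DDQ oxidative cyclisation of the 3-prenyl-2-hydroxy unit gives 6 with the same regiochemistry.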